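**Retrosynthetic overview**
1. Open the pyranone of Agecorynin F at O1–C8a and remove the 5'-OMe. Both C–O bonds come from one dibromo 1,3-diketone in a single Cu/NaOMe operation. Ring C is the only ring made, and it is made last.
2. The dibromo diketone comes from a crossed Claisen condensation of a 6-bromo-2-hydroxy-3,4-dimethoxyacetophenone (ring A) with methyl 5-bromo-2,3,4-trimethoxybenzoate (ring B).
3. The ring A ketone comes from 5-bromo-1,2,3-trimethoxybenzene by Friedel–Crafts acetylation with in-flask chelation demethylation. The freed OH is never used for ring closure and ends as the 5-OH, so no late deprotection is needed.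
4. The ring B ester comes from methyl 2,3,4-trimethoxybenzoate by C5-selective bromination.
5. Rings A and B are bought, and the route is convergent (1 + 1 + 2 steps).

Assumption: the target SMILES has no stereocentre, stereogenic axis or stereogenic double bond, so the compound is achiral and needs no enantiocontrol.

**Step 1**
Reactants: 1 5-bromo-1,2,3-trimethoxybenzene
Product: 3 1-(6-bromo-2-hydroxy-3,4-dimethoxyphenyl)ethan-1-one, via 6-bromo-2,3,4-trimethoxyacetophenone 2 (not isolated)
Conditions: AcCl (1.3 equiv), AlCl3 (3.0 equiv), CH2Cl2, 0 to 40 °C, 6 h; ice/2 M HCl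
Reagents that add atoms: acetyl chloride CC(=O)Cl
Why: Friedel–Crafts acylation can only enter one of the two equivalent free positions of 1 (ortho and para to OMe, as in the well-behaved acylation of 3,4,5-trimethoxytoluene), and the excess AlCl3 held in the C=O/ortho-OMe chelate of 2 then cleaves only that methyl ether (chelation-controlled demethylation), which frees the oxygen that ends as the 5-OH.

**Step 2**
Reactants: 4 methyl 2,3,4-trimethoxybenzoate
Product: 5 methyl 5-bromo-2,3,4-trimethoxybenzoate
Conditions: NBS (1.05 equiv), MeCN, 40 °C, 12 h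
Reagents that add atoms: N-bromosuccinimide O=C1CCC(=O)N1Br
Why: Electrophilic aromatic bromination goes to C5, which is para to the 2-OMe, ortho to the 4-OMe and meta to the ester, whereas C6 is ortho to the ester and activated only by the twisted 3-OMe.

**Step 3**
Reactants: 3 1-(6-bromo-2-hydroxy-3,4-dimethoxyphenyl)ethan-1-one; 5 methyl 5-bromo-2,3,4-trimethoxybenzoate
Product: 6 1-(6-bromo-2-hydroxy-3,4-dimethoxyphenyl)-3-(5-bromo-2,3,4-trimethoxyphenyl)propane-1,3-dione
Conditions: NaH (4 equiv), THF, 0 °C to reflux, 4 h; cold 1 M HCl to pH 4–5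
Reagents that add atoms: none
Why: Crossed Claisen condensation in which 3 is the only enolisable partner and 5 the only acyl donor, irreversible deprotonation of the diketone drives the equilibrium, both aryl bromides are inert to NaH, and the cold weakly acidic quench avoids cyclodehydration.

**Step 4**
Reactants: 6 1-(6-bromo-2-hydroxy-3,4-dimethoxyphenyl)-3-(5-bromo-2,3,4-trimethoxyphenyl)propane-1,3-dione
Product: 8 Agecorynin F (5-hydroxy-6,7-dimethoxy-2-(2,3,4,5-tetramethoxyphenyl)-4H-chromen-4-one), via 5'-bromoflavone 7 (not isolated)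
Conditions: CuBr (20 mol %), NaOMe (8 equiv, 5.4 M in MeOH), DMF, N2, 80 °C 2 h then 105 °C 10 h; 1 M HCl, EDTA wash
Reagents that add atoms: sodium methoxide [Na+].[O-]C
Why: Proposed new method: excess methoxide turns 6 into its phenoxide/diketonate dianion, which leaves no electrophilic C=O for the classical phenol-to-carbonyl cyclodehydration (that path would give the 7,8-dimethoxy isomer) and is itself a β-diketonate ligand for Cu(I); carbonyl-assisted oxidative addition into the ortho C–Br of ring A and C–O reductive elimination from the distal enolate oxygen close the pyranone through O1–C8a to 7, whose 5-oxido-4-keto chelate keeps copper in solution for the slower intermolecular Ullmann methoxylation of C5'–Br, a bromide that cannot cyclise because it is meta to the carbonyl; the closest known reaction types are the Cu-catalysed or base-only intramolecular O-arylation of 1-(2-haloaryl)-1,3-diketones to flavones and the CuBr/NaOMe methanolysis of bromoarenes and bromoflavones, which have been shown neither in tandem nor on a substrate with a free ortho'-OH that offers a rival ring closure.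

**Compound list**
1 | 5-bromo-1,2,3-trimethoxybenzene | COc1cc(Br)cc(OC)c1OC | starting material
2 | 1-(6-bromo-2,3,4-trimethoxyphenyl)ethan-1-one (6-bromo-2,3,4-trimethoxyacetophenone) | CC(=O)c1c(Br)cc(OC)c(OC)c1OC | intermediate
3 | 1-(6-bromo-2-hydroxy-3,4-dimethoxyphenyl)ethan-1-one | CC(=O)c1c(Br)cc(OC)c(OC)c1O | intermediate
4 | methyl 2,3,4-trimethoxybenzoate | COC(=O)c1ccc(OC)c(OC)c1OC | starting material
5 | methyl 5-bromo-2,3,4-trimethoxybenzoate | COC(=O)c1cc(Br)c(OC)c(OC)c1OC | intermediate
6 | 1-(6-bromo-2-hydroxy-3,4-dimethoxyphenyl)-3-(5-bromo-2,3,4-trimethoxyphenyl)propane-1,3-dione | COc1cc(Br)c(C(=O)CC(=O)c2cc(Br)c(OC)c(OC)c2OC)c(O)c1OC | intermediate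
7 | 2-(5-bromo-2,3,4-trimethoxyphenyl)-5-hydroxy-6,7-dimethoxy-4H-chromen-4-one (5'-bromoflavone) | COc1cc2oc(-c3cc(Br)c(OC)c(OC)c3OC)cc(=O)c2c(O)c1OC | intermediate
8 | Agecorynin F, 5-hydroxy-6,7-dimethoxy-2-(2,3,4,5-tetramethoxyphenyl)-4H-chromen-4-one | COc1cc(-c2cc(=O)c3c(O)c(OC)c(OC)cc3o2)c(OC)c(OC)c1OC | target

**Total step count:** 4.
**Longest linear sequence:** 3 (1 → 3 → 6 → 8, or 4 → 5 → 6 → 8).

**Steps most likely to fail**

Step 4 (the new tandem C–O coupling).
- The phenoxide may attack the distal carbonyl and give the 5-bromo-7,8-dimethoxy isomer.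
- Cu/methoxide may cause hydrodebromination.
- Methoxide may open the finished pyranone. Re-closure should favour the 5,6,7-oxygenation pattern, but material can be lost.

The fallback uses only known chemistry, keeps the phenol masked through both copper steps and runs them separately. It sets out from 1 and comes back at 8. Acylation of 1 with AcCl/SnCl4 (CH2Cl2, 0 °C) stops at 2, which is isolated. Claisen condensation of 2 with 5 (NaH, THF) gives 1-(6-bromo-2,3,4-trimethoxyphenyl)-3-(5-bromo-2,3,4-trimethoxyphenyl)propane-1,3-dione F1. The established CuI/K2CO3/DMF (110 °C) O-arylation of 2-bromoaryl diketones gives 2-(5-bromo-2,3,4-trimethoxyphenyl)-5,6,7-trimethoxy-4H-chromen-4-one F2. CuBr/NaOMe/DMF methanolysis gives 5,6,7-trimethoxy-2-(2,3,4,5-tetramethoxyphenyl)-4H-chromen-4-one F3. BCl3 (1.2 equiv, CH2Cl2, −78 to 0 °C) then removes only the peri 5-O-methyl group and delivers 8.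

Step 1 (hindered acylation of an electron-rich aryl bromide under AlCl3).
- Conversion may be slow.
- Acid may cause loss or migration of bromine.
- The 3-OMe may also be cleaved.

The fallback replaces electrophilic substitution by directed metalation. It sets out from 1 and comes back at 3. LDA (THF, −78 °C) deprotonates the position between Br and OMe, as with 3-bromoanisoles. Trapping with N-methoxy-N-methylacetamide gives 2, which is isolated. A separate BCl3 demethylation (1.1 equiv, CH2Cl2, −78 to 0 °C) of the ortho-OMe gives 3. No compound outside the list is made.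

Step 3 (intermolecular Claisen condensation of two ortho-substituted partners).
- Conversion may be low.
- The ester may be consumed by adventitious hydroxide.

The fallback makes the acyl transfer intramolecular. It sets out from 5 and 3 and comes back at 6. Saponification of 5 (LiOH, THF/H2O) gives 5-bromo-2,3,4-trimethoxybenzoic acid F4. Treatment with (COCl)2 and cat. DMF gives 5-bromo-2,3,4-trimethoxybenzoyl chloride F5. O-acylation of 3 (pyridine, DMAP) gives 2-acetyl-3-bromo-5,6-dimethoxyphenyl 5-bromo-2,3,4-trimethoxybenzoate F6. The Baker–Venkataraman rearrangement (KOH, pyridine, 50 °C) then gives 6.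

**Further compounds**
F1 | step 4 | 1-(6-bromo-2,3,4-trimethoxyphenyl)-3-(5-bromo-2,3,4-trimethoxyphenyl)propane-1,3-dione | COc1cc(Br)c(C(=O)CC(=O)c2cc(Br)c(OC)c(OC)c2OC)c(OC)c1OC
F2 | step 4 | 2-(5-bromo-2,3,4-trimethoxyphenyl)-5,6,7-trimethoxy-4H-chromen-4-one | COc1cc2oc(-c3cc(Br)c(OC)c(OC)c3OC)cc(=O)c2c(OC)c1OC
F3 | step 4 | 5,6,7-trimethoxy-2-(2,3,4,5-tetramethoxyphenyl)-4H-chromen-4-one | COc1cc2oc(-c3cc(OC)c(OC)c(OC)c3OC)cc(=O)c2c(OC)c1OC
F0 | step 1 | none | none
F4 | step 3 | 5-bromo-2,3,4-trimethoxybenzoic acid | OC(=O)c1cc(Br)c(OC)c(OC)c1OC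
F5 | step 3 | 5-bromo-2,3,4-trimethoxybenzoyl chloride | ClC(=O)c1cc(Br)c(OC)c(OC)c1OC
F6 | step 3 | 2-acetyl-3-bromo-5,6-dimethoxyphenyl 5-bromo-2,3,4-trimethoxybenzoate | CC(=O)c1c(Br)cc(OC)c(OC)c1OC(=O)c2cc(Br)c(OC)c(OC)c2OC
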